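**Plan**
Retrosynthesis: the oxolane is cut at both CH2–CH bonds (C2–C3 and C5–C4), which leaves the three-atom unit C2–O1–C5 and a C3=C4 alkene. Before that, the carbinol C–H bond (ketone reduction) and the carbinol–aryl bond (Weinreb ketone synthesis) are cut.
Enabling feature: O1 is flanked by two unsubstituted CH2 groups, so C2–O1–C5 is the symmetric parent carbonyl ylide (no regiochemistry). The cis C3/C4 pair is a Z-alkene, locked and activated by tying the benzylic carbon of the future 4-benzyl group to the C3 carboxyl carbon as a 5-aryl-2(5H)-furanone (ring A).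
Forward: ring A from O-benzylisovanillin (alkynylation, semihydrogenation, lactonisation); oxolane ring B by [3+2] cycloaddition onto ring A; ring A opened by benzylic C–O hydrogenolysis, which reveals ArCH2 and CO2H; then Weinreb amide, aryl ketone, carbinol, desilylation.
Stereochemistry: C5 of the butenolide (catalytic asymmetric alkynylation) steers the ylide anti and sets both ring centres, cis by the ring-locked Z geometry, and is then erased. The carbinol centre comes from reagent-controlled CBS reduction.

Key step: step 4

Assumption: (S,S)-ProPhenol is written in step 1 as the antipode that gives the (R)-carbinol 3 from an aryl aldehyde; if the sense of induction is the opposite, the (R,R)-ligand is used and nothing else changes.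

Step 1
Reactants: 1 3-(benzyloxy)-4-methoxybenzaldehyde; 2 methyl propiolate
Product: 3 methyl (R)-4-[3-(benzyloxy)-4-methoxyphenyl]-4-hydroxybut-2-ynoate
Conditions: (S,S)-ProPhenol (10 mol %), Me2Zn (3 equiv), Ph3PO (20 mol %), toluene, 4 °C; sat. NH4Cl
Reagents that add atoms: none
Why: Zinc–ProPhenol-catalysed asymmetric alkynylation of an aromatic aldehyde, in which Me2Zn deprotonates the propiolate and the dinuclear zinc alkoxide complex delivers the alkynyl group to one carbonyl face, setting the carbinol centre that becomes C5 of the butenolide.

Step 2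
Reactants: 3 methyl (R)-4-[3-(benzyloxy)-4-methoxyphenyl]-4-hydroxybut-2-ynoate
Product: 5 (S)-5-[3-(benzyloxy)-4-methoxyphenyl]furan-2(5H)-one, via (Z)-hydroxy enoate 4 (not isolated)
Conditions: H2 (1 atm), Pd/CaCO3 poisoned with Pb(OAc)2 (Lindlar catalyst), quinoline, EtOAc, rt; then PPTS (cat.), CH2Cl2, rt
Reagents that add atoms: none
Why: Syn semihydrogenation on the lead-poisoned palladium surface (Lindlar reduction) should give only the Z-enoate 4, whose hydroxyl and ester groups are then close enough to lactonise with loss of methanol, while the carbinol centre is untouched (its descriptor changes only through the priority rules) and the benzyl ether survives the poisoned catalyst.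

Step 3
Reactants: 6 (trimethylsilyl)methanol
Product: 7 (chloromethoxymethyl)trimethylsilane
Conditions: paraformaldehyde, HCl (g), neat, 0 °C; dry over CaCl2, distil
Reagents that add atoms: paraformaldehyde (as formaldehyde), C=O; hydrogen chloride, Cl
Why: Acid-mediated chloromethylation of an alcohol, in which the hemiformal ionises to the oxocarbenium ion and is captured by chloride, gives the α-chloro ether that carries the whole C–O–C unit of the dipole.

Step 4
Reactants: 5 (S)-5-[3-(benzyloxy)-4-methoxyphenyl]furan-2(5H)-one; 7 (chloromethoxymethyl)trimethylsilane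
Product: 9 (3S,3aR,6aS)-3-[3-(benzyloxy)-4-methoxyphenyl]tetrahydro-1H,3H-furo[3,4-c]furan-1-one, via carbonyl ylide 8 (not isolated)
Conditions: CsF (3 equiv), 7 (2.5 equiv, slow addition), MeCN, rt
Reagents that add atoms: none
Why: Fluoride attacks the silicon of 7, and loss of Me3SiF and chloride (a 1,3-elimination) releases the nonstabilised parent carbonyl ylide 8, whose electron-rich 4π C–O–C system adds in a concerted, suprafacial [4π+2π] cycloaddition across the electron-poor C3=C4 bond of butenolide 5 (dipole HOMO with the lactone-lowered alkene LUMO), forming both CH2–CH bonds at once. The closest known reaction type is the fluoride-induced generation of this ylide from chloromethyl silylmethyl ethers with trapping by α,β-unsaturated esters, together with the anti-selective additions of nonstabilised azomethine and thiocarbonyl ylides to 5-substituted 2(5H)-furanones. Ring B (the oxolane) is closed by the cycloaddition itself and not by a separate cyclisation, and it can only be cis-fused to ring A because the dipolarophile is a Z-alkene held in a five-membered lactone and both new bonds form on the same face. The two new stereocentres C3a and C6a are controlled by the C5 aryl group of (S)-5, which blocks its own face so that the ylide approaches anti and gives (3aR,6aS). Only facial selectivity is needed, because the dipole is symmetric (no regiochemistry), the ester carbonyl is not a dipolarophile for this ylide, and the aryl group sits on the carbon next to the reacting alkene, where it shields best. Slow generation of 8 from excess 7 should keep ylide dimerisation behind the cycloaddition, and once the alkene is consumed the benzylic centre of 9 is no longer acidic.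

Step 5
Reactants: 9 (3S,3aR,6aS)-3-[3-(benzyloxy)-4-methoxyphenyl]tetrahydro-1H,3H-furo[3,4-c]furan-1-one
Product: 10 (3S,4R)-4-(3-hydroxy-4-methoxybenzyl)tetrahydrofuran-3-carboxylic acid
Conditions: H2 (3 atm), 10% Pd/C, AcOH–EtOAc, 40 °C
Reagents that add atoms: none
Why: Heterogeneous hydrogenolysis cleaves the lactone C3–O bond, which is benzylic to an electron-rich para-methoxy arene, together with the benzyl ether, so that ring A opens to the carboxylic acid, the controller centre is erased as the benzylic CH2, and the two ring stereocentres (not benzylic and not enolised in acetic acid) are left as set.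

Step 6
Reactants: 10 (3S,4R)-4-(3-hydroxy-4-methoxybenzyl)tetrahydrofuran-3-carboxylic acid
Product: 11 (3S,4R)-4-(3-hydroxy-4-methoxybenzyl)-N-methoxy-N-methyltetrahydrofuran-3-carboxamide
Conditions: MeNHOMe·HCl, EDC·HCl, HOBt, N-methylmorpholine, CH2Cl2, 0 °C to rt
Reagents that add atoms: N,O-dimethylhydroxylamine hydrochloride, CNOC.Cl
Why: Carbodiimide amide coupling through the HOBt ester (Weinreb amide formation) should proceed with the phenol unprotected because the amine is the better nucleophile, and the weak base at low temperature should keep the cis α-centre from epimerising.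

Step 7
Reactants: 12 5-bromo-2-methoxyphenol
Product: 13 (5-bromo-2-methoxyphenoxy)(tert-butyl)dimethylsilane
Conditions: TBSCl, imidazole, DMF, rt
Reagents that add atoms: tert-butyldimethylsilyl chloride, CC(C)(C)[Si](C)(C)Cl
Why: Imidazole-assisted silylation of a phenol gives a fluoride-labile ether that tolerates the organomagnesium and borane steps and sits meta to the bromine, so no silyl migration is possible after metalation.

Step 8
Reactants: 11 (3S,4R)-4-(3-hydroxy-4-methoxybenzyl)-N-methoxy-N-methyltetrahydrofuran-3-carboxamide; 13 (5-bromo-2-methoxyphenoxy)(tert-butyl)dimethylsilane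
Product: 15 {3-[(tert-butyldimethylsilyl)oxy]-4-methoxyphenyl}[(3S,4R)-4-(3-hydroxy-4-methoxybenzyl)tetrahydrofuran-3-yl]methanone, via aryl Grignard reagent 14 (not isolated)
Conditions: 13 (3.2 equiv), Mg turnings, THF, 40 °C; then 11, THF, −20 to 0 °C; cold sat. NH4Cl
Reagents that add atoms: none
Why: Weinreb ketone synthesis, in which the first equivalent of 14 deprotonates the phenol and the next adds to the amide to give a magnesium-chelated tetrahedral intermediate that neither over-adds nor enolises and collapses to the ketone only on the cold quench, so the cis C3 centre should stay intact.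

Step 9
Reactants: 15 {3-[(tert-butyldimethylsilyl)oxy]-4-methoxyphenyl}[(3S,4R)-4-(3-hydroxy-4-methoxybenzyl)tetrahydrofuran-3-yl]methanone
Product: 16 (S)-{3-[(tert-butyldimethylsilyl)oxy]-4-methoxyphenyl}[(3S,4R)-4-(3-hydroxy-4-methoxybenzyl)tetrahydrofuran-3-yl]methanol
Conditions: 2-methyl-CBS-oxazaborolidine [1-methyl-3,3-diphenyltetrahydro-1H,3H-pyrrolo[1,2-c][1,3,2]oxazaborole] (0.3 equiv, antipode chosen to give the (S)-carbinol), BH3·SMe2 (2.5 equiv), THF, −20 °C; MeOH
Reagents that add atoms: none
Why: Corey–Bakshi–Shibata reduction, in which the oxazaborolidine–borane complex binds the ketone oxygen with the aryl group as the large substituent and delivers hydride to the face that gives the (S)-carbinol, reagent control being relied on to outweigh the substrate's Felkin preference while the first equivalent of borane is taken up by the phenol.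

Step 10
Reactants: 16 (S)-{3-[(tert-butyldimethylsilyl)oxy]-4-methoxyphenyl}[(3S,4R)-4-(3-hydroxy-4-methoxybenzyl)tetrahydrofuran-3-yl]methanol
Product: 17 (S)-(3-hydroxy-4-methoxyphenyl)[(3S,4R)-4-(3-hydroxy-4-methoxybenzyl)tetrahydrofuran-3-yl]methanol
Conditions: Bu4NF (1.2 equiv), AcOH (1.2 equiv), THF, 0 °C
Reagents that add atoms: none
Why: Fluoride-induced desilylation of the aryl silyl ether, driven by Si–F bond formation and buffered with acetic acid, should leave the acid-sensitive para-methoxybenzylic alcohol and the oxolane untouched.

**Compound list**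
1 | 3-(benzyloxy)-4-methoxybenzaldehyde | COc1ccc(C=O)cc1OCc1ccccc1 | starting material
2 | methyl propiolate | C#CC(=O)OC | starting material
3 | methyl (R)-4-[3-(benzyloxy)-4-methoxyphenyl]-4-hydroxybut-2-ynoate | COC(=O)C#C[C@H](O)c1ccc(OC)c(OCc2ccccc2)c1 | intermediate
4 | methyl (S,Z)-4-[3-(benzyloxy)-4-methoxyphenyl]-4-hydroxybut-2-enoate | COC(=O)/C=C\[C@H](O)c1ccc(OC)c(OCc2ccccc2)c1 | intermediate
5 | (S)-5-[3-(benzyloxy)-4-methoxyphenyl]furan-2(5H)-one | COc1ccc(cc1OCc1ccccc1)[C@H]1OC(=O)C=C1 | intermediate
6 | (trimethylsilyl)methanol | C[Si](C)(C)CO | starting material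
7 | (chloromethoxymethyl)trimethylsilane | C[Si](C)(C)COCCl | intermediate
8 | formaldehyde O-methylide (parent carbonyl ylide) | [CH2-][O+]=C | intermediate
9 | (3S,3aR,6aS)-3-[3-(benzyloxy)-4-methoxyphenyl]tetrahydro-1H,3H-furo[3,4-c]furan-1-one (cis-fused, aryl anti to ring B) | COc1ccc(cc1OCc1ccccc1)[C@H]1OC(=O)[C@@H]2COC[C@H]12 | intermediate
10 | (3S,4R)-4-(3-hydroxy-4-methoxybenzyl)tetrahydrofuran-3-carboxylic acid (cis) | COc1ccc(C[C@H]2COC[C@H]2C(=O)O)cc1O | intermediate
11 | (3S,4R)-4-(3-hydroxy-4-methoxybenzyl)-N-methoxy-N-methyltetrahydrofuran-3-carboxamide | COc1ccc(C[C@H]2COC[C@H]2C(=O)N(C)OC)cc1O | intermediate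
12 | 5-bromo-2-methoxyphenol | COc1ccc(Br)cc1O | starting material
13 | (5-bromo-2-methoxyphenoxy)(tert-butyl)dimethylsilane | COc1ccc(Br)cc1O[Si](C)(C)C(C)(C)C | intermediate
14 | {3-[(tert-butyldimethylsilyl)oxy]-4-methoxyphenyl}magnesium bromide | COc1ccc([Mg]Br)cc1O[Si](C)(C)C(C)(C)C | intermediate
15 | {3-[(tert-butyldimethylsilyl)oxy]-4-methoxyphenyl}[(3S,4R)-4-(3-hydroxy-4-methoxybenzyl)tetrahydrofuran-3-yl]methanone | COc1ccc(C[C@H]2COC[C@H]2C(=O)c2ccc(OC)c(O[Si](C)(C)C(C)(C)C)c2)cc1O | intermediate
16 | (S)-{3-[(tert-butyldimethylsilyl)oxy]-4-methoxyphenyl}[(3S,4R)-4-(3-hydroxy-4-methoxybenzyl)tetrahydrofuran-3-yl]methanol | COc1ccc(C[C@H]2COC[C@H]2[C@H](O)c2ccc(OC)c(O[Si](C)(C)C(C)(C)C)c2)cc1O | intermediate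
17 | (S)-(3-hydroxy-4-methoxyphenyl)[(3S,4R)-4-(3-hydroxy-4-methoxybenzyl)tetrahydrofuran-3-yl]methanol | COc1ccc(C[C@H]2COC[C@H]2[C@H](O)c2ccc(OC)c(O)c2)cc1O | target

Total step count: 10. Longest linear sequence: 8 steps (steps 1, 2, 4, 5, 6, 8, 9, 10); steps 3 and 7 are side branches.

**Steps most likely to fail**

Step 4. The fluoride base may deprotonate 5 at C5, which is benzylic and vinylogous to the lactone carbonyl, faster than the ylide is trapped. The controller centre would then racemise through the 2-oxidofuran, the alkene would drift out of conjugation into the unreactive 2(3H)-furanone, and ylide dimerisation would take over. The fallback sets out from 7 and comes back at 10. The ylide from 7 (CsF, MeCN) is trapped with purchased dimethyl maleate, which has no stereocentre to lose, to give meso dimethyl cis-tetrahydrofuran-3,4-dicarboxylate F1. LiOH (THF–H2O) gives meso cis-tetrahydrofuran-3,4-dicarboxylic acid F2, and Ac2O at reflux closes it to the meso anhydride cis-tetrahydro-1H,3H-furo[3,4-c]furan-1,3-dione F3. Purchased 2-(benzyloxy)-4-bromo-1-methoxybenzene is converted with n-BuLi (THF, −78 °C) into [3-(benzyloxy)-4-methoxyphenyl]lithium F4 and then with Zn(OTf)2 into [3-(benzyloxy)-4-methoxyphenyl]zinc triflate F5. F5 opens F3 enantioselectively under [Rh(cod)Cl]2 and a chiral TADDOL-derived phosphoramidite (antipode chosen to acylate the carbonyl that leads to the (3S,4R) series) to give (3S,4R)-4-[3-(benzyloxy)-4-methoxybenzoyl]tetrahydrofuran-3-carboxylic acid F6. H2, Pd/C in AcOH with a trace of HClO4 then takes the electron-rich aryl ketone down to the methylene and removes the benzyl ether to give 10. In this fallback the ring stereocentres come from catalyst-controlled desymmetrisation of a meso compound and not from a labile controller centre.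

Step 9. The reduction is mismatched: the substrate's Felkin–Anh preference (ring carbon C4 anti to the incoming hydride) favours the (R)-carbinol, so reagent control may be only partial, and the free phenol consumes borane and may erode catalyst control. The result would be poor facial selectivity. The fallback sets out from 11 and comes back at 16. Amide 11 is reduced with i-Bu2AlH (THF, −78 °C) to (3S,4R)-4-(3-hydroxy-4-methoxybenzyl)tetrahydrofuran-3-carbaldehyde F7, which is used crude and treated at −78 °C with excess 14 after precomplexation with MgBr2·OEt2. With the aryl group as the nucleophile, both the Felkin–Anh model and chelation between the carbonyl and the ring oxygen direct attack to the face that gives the (S)-carbinol, so substrate control and the required configuration coincide and 16 should form directly.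

Step 5. Hydrogenolysis may stop after O-debenzylation with the lactone C–O bond intact, or may need forcing acidic conditions under which the arene is over-reduced. The fallback sets out from 9 and comes back at 11. The lactone is first opened with MeNHOMe·HCl and Me3Al (CH2Cl2, 0 °C to rt) to (3S,4R)-4-{(S)-[3-(benzyloxy)-4-methoxyphenyl](hydroxy)methyl}-N-methoxy-N-methyltetrahydrofuran-3-carboxamide F8. Its free para-alkoxybenzylic alcohol is hydrogenolysed far more easily than the lactone (H2, Pd/C, EtOH, rt, neutral), together with the benzyl ether, to give 11, so that step 6 is not needed.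

Further compounds
F1 | step 4 | dimethyl cis-tetrahydrofuran-3,4-dicarboxylate (meso) | COC(=O)[C@H]1COC[C@H]1C(=O)OC
F2 | step 4 | cis-tetrahydrofuran-3,4-dicarboxylic acid (meso) | OC(=O)[C@H]1COC[C@H]1C(=O)O
F3 | step 4 | cis-tetrahydro-1H,3H-furo[3,4-c]furan-1,3-dione (meso anhydride) | O=C1OC(=O)[C@@H]2COC[C@H]12
F4 | step 4 | [3-(benzyloxy)-4-methoxyphenyl]lithium | COc1ccc([Li])cc1OCc1ccccc1
F5 | step 4 | [3-(benzyloxy)-4-methoxyphenyl]zinc triflate | COc1ccc([Zn]OS(=O)(=O)C(F)(F)F)cc1OCc1ccccc1
F6 | step 4 | (3S,4R)-4-[3-(benzyloxy)-4-methoxybenzoyl]tetrahydrofuran-3-carboxylic acid | COc1ccc(C(=O)[C@H]2COC[C@H]2C(=O)O)cc1OCc1ccccc1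
F7 | step 9 | (3S,4R)-4-(3-hydroxy-4-methoxybenzyl)tetrahydrofuran-3-carbaldehyde | COc1ccc(C[C@H]2COC[C@H]2C=O)cc1O
F8 | step 5 | (3S,4R)-4-{(S)-[3-(benzyloxy)-4-methoxyphenyl](hydroxy)methyl}-N-methoxy-N-methyltetrahydrofuran-3-carboxamide | COc1ccc(cc1OCc1ccccc1)[C@@H](O)[C@H]1COC[C@H]1C(=O)N(C)OC
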